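**Retrosynthetic overview**

- Numbering follows 6H-isochromene-6,8(7H)-dione: pyran ring B is C1, O2, C3, C4, C4a, C8a; carbocycle ring A is C4a, C5, C6, C7, C8, C8a. The decanoate is attached last, to the tertiary alcohol.
- Key disconnection: C6–C7 and C8–C8a. C7/C8, with the methyl group and the carbinol oxygen, is (S)-lactic acid used as its pivalaldehyde acetal; C6–C5–C4a–C8a–C1 with O2 is 4-(non-1-yn-1-yl)-2H-pyran-2-one.
- Enabling feature: C7 is a lactate α-carbon flanked by the two ring A carbonyls C6 and C8, and the chain O2–C1H=C8a–C4a=C5H–C6(=O) is a ring-opened 2-pyranone. The pyranone is therefore an acyl donor at C6 whose own leaving group, the C1 enolate, is the C8a nucleophile that closes ring A on the lactate carbonyl.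
- Ring order: sacrificial pyranone, then ring A by a Claisen/ring-opening/Dieckmann cascade, then ring B by 6-endo-dig addition of the C1 oxygen to the alkyne in the same pot, then the ester.

Key step: step 5

Remark: methyl 5,5-dimethoxy-3-oxopentanoate is taken as a catalogue β-keto ester. C7 of the target is R (priority O > C8 > C6 > CH3), which corresponds to replacing the α-hydrogen of (S)-lactic acid by C6 with retention.

Step 1
Reactants: 1 (S)-lactic acid; 2 pivalaldehyde
Product: 3 (2S,5S)-2-tert-butyl-5-methyl-1,3-dioxolan-4-one (tert-butyl and methyl cis)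
Conditions: TsOH·H2O (cat.), H2SO4 (cat.), pentane, reflux, Dean–Stark; crystallization from pentane/Et2O, −78 °C
Reagents that add atoms: none
Why: Acid-catalysed acetalization of the α-hydroxy acid with azeotropic removal of water; the acetal stereocenter is set under thermodynamic control by the lactate center, the cis isomer being favoured and purified by low-temperature crystallization.

Step 2
Reactants: 4 methyl 5,5-dimethoxy-3-oxopentanoate
Product: 5 4-hydroxy-2H-pyran-2-one
Conditions: 90% aq. H2SO4, 0 °C → rt; then ice-water
Reagents that add atoms: water, O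
Why: Acid unmasks the aldehyde and the resulting 3,5-dioxopentanoate should undergo enol-lactonization onto the methyl ester, the cyclodehydration by which 3,5-dioxo esters give 4-hydroxy-2-pyranones.

Step 3
Reactants: 5 4-hydroxy-2H-pyran-2-one
Product: 6 2-oxo-2H-pyran-4-yl 4-methylbenzenesulfonate
Conditions: TsCl, Et3N, CH2Cl2, 0 °C
Reagents that add atoms: 4-toluenesulfonyl chloride, Cc1ccc(cc1)S(=O)(=O)Cl
Why: O-Sulfonylation of the acidic vinylogous-acid hydroxyl gives a vinylogous acyl tosylate that is activated for oxidative addition.

Step 4
Reactants: 6 2-oxo-2H-pyran-4-yl 4-methylbenzenesulfonate; 7 1-nonyne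
Product: 8 4-(non-1-yn-1-yl)-2H-pyran-2-one
Conditions: PdCl2(PPh3)2 (cat.), CuI (cat.), i-Pr2NEt, MeCN, 50 °C
Reagents that add atoms: none
Why: Sonogashira coupling of an electron-poor 4-sulfonyloxy-2-pyranone, a pseudohalide class known to couple with terminal alkynes, with a non-nucleophilic amine that spares the lactone.

Step 5
Reactants: 3 (2S,5S)-2-tert-butyl-5-methyl-1,3-dioxolan-4-one; 8 4-(non-1-yn-1-yl)-2H-pyran-2-one
Product: 11 (R)-3-heptyl-7-hydroxy-7-methyl-6H-isochromene-6,8(7H)-dione, via lithium dienolate 9 (not isolated), via formyl vinylogous acid 10 (not isolated)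
Conditions: LiHMDS, THF, −78 °C (3 added to the base); then 8, −78 → 0 °C; AcOH; then aq. KH2PO4/K2HPO4 (pH 7), MeCN, rt
Reagents that add atoms: none
Why: Proposed new method: the lithium enolate of 3 should add, on the face anti to the tert-butyl group, to the enol-lactone carbonyl of 8 (crossed Claisen acylation, C6–C7); the tetrahedral adduct collapses with opening of the pyranone to the formyl dienolate 9, whose α-carbon C8a then attacks the activated acetal-ester carbonyl C8 of the dioxolanone (Dieckmann acylation, C8–C8a) with loss of pivalaldehyde to give 10 as its stabilized enolate. The closest known reaction types are C-acylation of the enolate of this dioxolanone (including its self-condensation at the dioxolanone carbonyl, which shows both acyl transfers), carbanion-induced ring opening and ring transformation of 2-pyranones, and the Dieckmann condensation. Ring A closes in a 6-(enolexo)-exo-trig mode, for which the pyranone delivers C6 and C8a cis on the C4a=C5 double bond; ring B then closes by 6-endo-dig oxa-Michael addition of the C1 enol oxygen to the enynone under the phosphate buffer, a closure known for 2-alkynyl formyl dienones of this kind. The only stereocenter, C7, is set in the Claisen step by the acetal carbon of 3 (self-regeneration of stereocenters: the acyl group takes the place of the lactate hydrogen with retention, which corresponds to 7R); it should not be lost afterwards, because C7 is quaternary and the formyl group on C8a keeps C6 and C8 constitutionally different. The step needs 1,2-attack at the lactone carbonyl in preference to 1,6-addition at C1 or at the alkyne and to proton transfer; the hard, hindered lithium enolate at −78 °C, the activated enol-ester carbonyl and the fully substituted C4a are counted on to secure it, and C-acylation at C8a is the only closure of dienolate 9 that gives an unstrained ring.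

Step 6
Reactants: 11 (R)-3-heptyl-7-hydroxy-7-methyl-6H-isochromene-6,8(7H)-dione; 12 decanoyl chloride
Product: 13 (R)-3-heptyl-7-methyl-6,8-dioxo-7,8-dihydro-6H-isochromen-7-yl decanoate (target)
Conditions: pyridine, DMAP (cat.), CH2Cl2, 0 °C → rt
Reagents that add atoms: none
Why: DMAP-catalysed O-acylation (acylpyridinium transfer) of the tertiary carbinol, the usual way to esterify 7-hydroxy azaphilones; C7 is quaternary and not involved, so its configuration should be retained.

**Compound list**

1 | (S)-lactic acid | C[C@H](O)C(=O)O | starting material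
2 | pivalaldehyde | CC(C)(C)C=O | starting material
3 | (2S,5S)-2-tert-butyl-5-methyl-1,3-dioxolan-4-one | C[C@@H]1O[C@H](C(C)(C)C)OC1=O | intermediate
4 | methyl 5,5-dimethoxy-3-oxopentanoate | COC(=O)CC(=O)CC(OC)OC | starting material
5 | 4-hydroxy-2H-pyran-2-one | OC1=CC(=O)OC=C1 | intermediate
6 | 2-oxo-2H-pyran-4-yl 4-methylbenzenesulfonate | Cc1ccc(cc1)S(=O)(=O)OC1=CC(=O)OC=C1 | intermediate
7 | 1-nonyne | CCCCCCCC#C | starting material
8 | 4-(non-1-yn-1-yl)-2H-pyran-2-one | CCCCCCCC#CC1=CC(=O)OC=C1 | intermediate
9 | lithium (1Z,3E)-dienolate of the ring-opened Claisen adduct, (2S,5R)-2-tert-butyl-5-methyl-4-oxo-1,3-dioxolan-5-yl ketone | [Li+].[O-]/C=C\C(C#CCCCCCCC)=C/C(=O)[C@@]1(C)O[C@H](C(C)(C)C)OC1=O | intermediate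
10 | formyl vinylogous acid, (S)-2,5-dihydroxy-5-methyl-6-(non-1-yn-1-yl)-4-oxocyclohexa-1,... written as the 6-formyl-5-hydroxy dienone tautomer | O[C@]1(C)C(=O)C=C(C#CCCCCCCC)C(C=O)=C1O | intermediate
11 | (R)-3-heptyl-7-hydroxy-7-methyl-6H-isochromene-6,8(7H)-dione | O[C@]1(C)C(=O)C=C2C=C(CCCCCCC)OC=C2C1=O | intermediate
12 | decanoyl chloride | CCCCCCCCCC(=O)Cl | starting material
13 | (R)-3-heptyl-7-methyl-6,8-dioxo-7,8-dihydro-6H-isochromen-7-yl decanoate | CCCCCCCCCC(=O)O[C@]1(C)C(=O)C=C2C=C(CCCCCCC)OC=C2C1=O | target

Total step count: 6. Longest linear sequence: 5 steps (4 → 5 → 6 → 8 → 11 → 13).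

**Steps most likely to fail**

1. Step 5. The enolate may add in a conjugate (1,6) sense at C1 of the pyranone or at the alkyne terminus, or may be quenched by proton transfer from the propargylic position, instead of acylating at the lactone carbonyl; the cascade may also stall at the dienolate stage without the Dieckmann closure. The fallback uses the established aromatic route, sets out from 1-nonyne 7 and comes back at 10. Vilsmeier formylation (POCl3, DMF) of commercial 5-bromo-1,3-dimethoxy-2-methylbenzene should give 6-bromo-2,4-dimethoxy-3-methylbenzaldehyde F1. Demethylation with BBr3 in CH2Cl2 should give 6-bromo-2,4-dihydroxy-3-methylbenzaldehyde F2. Sonogashira coupling with 7 (PdCl2(PPh3)2, CuI, Et3N, DMF) should give 2,4-dihydroxy-3-methyl-6-(non-1-yn-1-yl)benzaldehyde F3. Copper-mediated enantioselective oxidative dearomatization ([Cu(MeCN)4]PF6, sparteine, O2, i-Pr2NEt, DMAP, CH2Cl2, −78 → −10 °C), using the sparteine enantiomer or surrogate that leads to the 7R series, should then give 10, which is carried through the same buffered cycloisomerization to 11.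

2. Step 2. Intermolecular aldol self-condensation of the unmasked formyl keto ester may outrun enol-lactonization. The fallback introduces the alkyne before the ring is formed, sets out from 4 and comes back at 8. (E)-Selective enol triflation (Tf2O, aq. Me4NOH, hexane, 0 °C) should give methyl (E)-5,5-dimethoxy-3-(trifluoromethylsulfonyloxy)pent-2-enoate F4. Sonogashira coupling with 7 (PdCl2(PPh3)2, CuI, Et3N, THF) should give methyl (E)-3-(2,2-dimethoxyethyl)dodec-2-en-4-ynoate F5, in which the acetal arm is cis to the ester. Acid (TsOH·H2O, wet toluene, heat) should then unmask the aldehyde and lactonize it onto the cis ester to give 8; this substrate has no 1,3-dicarbonyl unit to self-condense, and the fallback also bypasses 5 and 6.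

3. Step 6. Acylation of the hindered tertiary carbinol may be slow, so that base-induced α-ketol ring contraction or attack of the nucleophilic catalyst on ring B competes. The fallback forms the C7–O bond oxidatively with the carboxylate already in place; it sets out from 1-nonyne 7 through aldehyde F3 of the first fallback and comes back at 13. Cycloisomerization of F3 with Au(OAc)3 (cat.) in TFA/1,2-dichloroethane should give 3-heptyl-6,8-dihydroxy-7-methyl-2-benzopyrylium trifluoroacetate F6. Wessely-type acyloxylative dearomatization with Pb(OAc)4 in decanoic acid/CH2Cl2 should deliver the racemic decanoate F7 directly. Preparative chromatography on a chiral stationary phase should separate 13 from its (S)-enantiomer F8.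

**Further compounds**

F1 | step 5 | 6-bromo-2,4-dimethoxy-3-methylbenzaldehyde | COc1cc(Br)c(C=O)c(OC)c1C
F2 | step 5 | 6-bromo-2,4-dihydroxy-3-methylbenzaldehyde | Oc1cc(Br)c(C=O)c(O)c1C
F3 | step 5 | 2,4-dihydroxy-3-methyl-6-(non-1-yn-1-yl)benzaldehyde | CCCCCCCC#Cc1cc(O)c(C)c(O)c1C=O
F4 | step 2 | methyl (E)-5,5-dimethoxy-3-(trifluoromethylsulfonyloxy)pent-2-enoate | COC(=O)/C=C(/OS(=O)(=O)C(F)(F)F)CC(OC)OC
F5 | step 2 | methyl (E)-3-(2,2-dimethoxyethyl)dodec-2-en-4-ynoate | COC(=O)/C=C(/C#CCCCCCCC)CC(OC)OC
F6 | step 6 | 3-heptyl-6,8-dihydroxy-7-methyl-2-benzopyrylium trifluoroacetate | CCCCCCCc1cc2cc(O)c(C)c(O)c2c[o+]1.[O-]C(=O)C(F)(F)F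
F7 | step 6 | racemic 3-heptyl-7-methyl-6,8-dioxo-7,8-dihydro-6H-isochromen-7-yl decanoate | CCCCCCCCCC(=O)OC1(C)C(=O)C=C2C=C(CCCCCCC)OC=C2C1=O
F8 | step 6 | (S)-3-heptyl-7-methyl-6,8-dioxo-7,8-dihydro-6H-isochromen-7-yl decanoate | CCCCCCCCCC(=O)O[C@@]1(C)C(=O)C=C2C=C(CCCCCCC)OC=C2C1=O
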